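A small charge of catalyst, 0.40 mM beside 0.80 M of starting material, goes into this flask, and what we watch is the split between target and side product rather than the clock.

| setting | south-east | south-west | north | flask |
|---|---|---|---|---|
| starting material | 0.80 M | 0.80 M | 0.40 M | 0.80 M |
| catalyst | 0.56 mM | 0.88 mM | 0.40 mM | 0.40 mM |
| remark | run made earlier | run made earlier | run made earlier |  |
| time |  |  |  | 40 min |

| run | time / min | target / % | side product / % |
|---|---|---|---|
| south-east | 8.00 | 75.9 | 22.0 |
| south-east | 15.0 | 77.8 | 20.3 |
| south-east | 25.0 | 77.8 | 22.4 |
| south-east | 30.0 | 77.7 | 20.7 |
| south-west | 8.00 | 84.9 | 15.9 |
| south-west | 15.0 | 85.8 | 15.1 |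
| south-west | 25.0 | 83.7 | 15.4 |
| south-west | 30.0 | 85.1 | 15.6 |
| north | 4.00 | 70.0 | 26.7 |
| north | 12.0 | 70.6 | 29.7 |
| north | 20.0 | 72.4 | 28.0 |
| north | 30.0 | 70.4 | 29.3 |

(scatter of a reading: 1 percentage point)

1. amount of target at 40 min, in percent of the starting material charged
2. amount of side product at 40 min, in percent of the starting material charged



The flask looks nearly like the south-east run: it has the same [starting material], but 0.40 mM of catalyst against 0.56 mM. That run stands flat from its first reading at 8.00 min, so we read it as an end point and pool its readings:

[catalyst]× = 0.56 mM × side product / target = 0.155 mM

This crossing [catalyst] is the level at which the selectivity, target over side product, reaches one if it grows in proportion to [catalyst]. The north run, at 0.40 M of starting material, reads 0.160 mM, the same within the scatter. The south-east run ends richer in target than the flask should because its catalyst stands at 3.61 times the crossing and the flask's at 2.58 times. Our own reckoning for the flask is: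

target = 0.40 mM / (0.40 mM + 0.155 mM) = 72.1%, side product 27.9%

The forecast gives 71.5% of target (69% to 74%) and 28% of side product (25.5% to 30.5%), holding that “The split is therefore proportional to catalyst and independent of starting material concentration”. Our target stands slightly higher than the forecast's.

The flask gives 71.4% of target and 28.6% of side product at 40.0 min, with starting material at 0%.

    starting material + catalyst → catalyst + target (k = 48.0 /M/s)
    starting material → side product (k = 0.00770 /s)

The flask's target over side product is 2.50, beside the 2.58 that our crossing gave it, and its split already stands at 71.3% of target after 4.00 min. The neighbouring flask, charged with 0.100 mM of catalyst, lies below the crossing, and the same reckoning gives it 39.2% of target. That neighbour ends with more side product than target, at 38.4% of target and 61.6% of side product.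

The runs were generated by integration with constants of no real substance, and the scatter is random.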